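The data were computed for an exercise.

all flasks: free catalyst 0.5 mol%
- larch: left-handed substrate 0.17 M; right-handed substrate 0.17 M; coupling partner 2 equiv; added ligand 4 mM; run made earlier
- alder: left-handed substrate 0.38 M; right-handed substrate 0.38 M; coupling partner 2 equiv; added ligand 4 mM; run made earlier
- elm: left-handed substrate 0.25 M; right-handed substrate 0.25 M; coupling partner 2 equiv; added ligand 6 mM; run made earlier
- flask: left-handed substrate 0.25 M; right-handed substrate 0.25 M; coupling partner 2.00 equiv; added ligand 4.0 mM

- larch (time / min: left-handed product / %, left-handed substrate / %): 0.417: 1, 46; 0.667: 1, 49; 1.33: 0, 46; 2.50: 4, 45; 5.00: 4, 45
- alder (time / min: left-handed product / %, left-handed substrate / %): 1.00: 4, 38; 2.00: 18, 40; 3.00: 16, 30; 4.00: 23, 27; 5.00: 29, 23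
- elm (time / min: left-handed product / %, left-handed substrate / %): 0.417: 0, 46; 1.33: 0, 50; 2.00: 2, 47; 3.00: 6, 51; 5.00: 9, 41

(scatter of a reading: 2 percentage points)

- free catalyst is single-handed; left-handed substrate and right-handed substrate are mirror images of each other, charged as a racemate, each of them at the stated concentration
- steps thought possible: coupling partner + free catalyst + left-handed substrate -> free catalyst + left-handed product; coupling partner + free catalyst + right-handed substrate -> free catalyst + right-handed product; free catalyst + added ligand <-> idle complex; 2 free catalyst -> spent catalyst

- factor on the rate of making left-handed product when 10% of the left-handed substrate and right-handed substrate together are converted if coupling partner is charged twice over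
- factor on the rate when 10% of the left-handed substrate and right-handed substrate together are converted if free catalyst is charged at 0.1 mol% instead

We start from the amounts: in this flask the catalyst charge, taken on the left-handed substrate, is 1.25 mM, less than the 4.0 mM of added ligand. So the ligand can hold the catalyst as idle complex, where [free catalyst] = [idle complex]/(K[added ligand]) with K the binding constant, but [added ligand] depends on how much is bound, so we iterate.

In a first round we count the ligand charge as free, and free catalyst then follows the charge, a factor 0.200 at the lower loading. But ligand in the idle complex isn't free, so in a second round we take the catalyst as bound. That leaves 2.75 mM of free ligand here and 3.75 mM at the lower loading. This flask then has 0.455 for catalyst charge over free ligand, the buffer ratio, and [free catalyst] is that ratio over K.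

With partner at equal equivalents, percent per minute goes as free catalyst times [left-handed substrate]. For alder against larch the first round gives a factor 5.00, and the second gives 7.49. The left-handed product at 5.00 min reads a factor 7.25, above the first, but larch's 4% carries a scatter of 2 percentage points, so this only leans.

At equal conversion substrate, partner and K cancel, so we commit to a factor of 0.147 on the rate at the lower loading. Doubled partner gives 2.11, counting what is consumed by then.

The forecast says 2 for doubled partner and 0.105 for the lower loading, on the ground “This indicates tight binding”; its factor for the lower loading is lower than ours.

The simulation gives 2.13 for doubled partner and 0.150 for the lower loading, a factor 1.43 above the forecast's number.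

    coupling partner + free catalyst + left-handed substrate → free catalyst + left-handed product (k = 4000 L² mol⁻² min⁻¹)
    coupling partner + free catalyst + right-handed substrate → free catalyst + right-handed product (k = 1600 L² mol⁻² min⁻¹)
    free catalyst + added ligand ⇌ idle complex, settled at all times (K = 13000 L mol⁻¹)
    2 free catalyst → spent catalyst (k = 2900 L mol⁻¹ min⁻¹)

 At equal conversion the idle complex holds 96.1% of the catalyst in this flask and 97.1% at the lower loading. In a further flask with twice the catalyst charged, the buffer ratio becomes 1.67, a factor 3.67, and the simulation's factor on the rate is 3.28.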